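**Plan**

1. Cuts, latest first: the C15 ester and C13=C14 of the side chain; C1=C10 of ring A; C4–C19 and C4–C3; then C9–C11, C8–C17 and C5–C4 on a ring B enone.
2. Forward: ring B is (R)-carvone, which receives its C5, C8 and C9 substituents. A γ-lactone spanning O–C10 and C5 is used to build quaternary C4. Ring A is closed last by titanium-mediated coupling of the C10 ketone with a C1 aldehyde, and the C11–C16 chain is finished afterwards.
3. The feature that allows this closure is the trisubstituted C1=C10 alkene of ring A, lying between quaternary C9 and the C5 methine. Both of its carbons can be carbonyl carbons (ring B ketone, aldehyde on the C4 arm) six atoms apart, so its position is fixed by construction.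
4. Stereochemistry: the carvone stereocentre (C6 isopropenyl, excised later) relays to C5, C8 and C9. C4 is set by alkylating the enolate of the cis-fused lactone on its convex face. The 13E geometry comes from the olefination.

Key step: step 13

Remark: halimane numbering is used (C17 on C8, C20 on C9, C16 on C13; the C4 carbon that ends as CO2H is called C18, the C4 methyl C19); "upper face" is the face of C17 and C20; the target SMILES is read as the (4S,5S,8R,9S,13E) isomer.

**Route**

Step 1
Reactants: 1 (R)-carvone; 2 ethyl bromoacetate
Product: 3 ethyl 2-[(1S,6R)-3-methyl-2-oxo-6-(prop-1-en-2-yl)cyclohex-3-en-1-yl]acetate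
Conditions: LiN(i-Pr)2, THF, −78 °C; then BrCH2CO2Et, HMPA, −78 → −20 °C
Reagents that add atoms: ethyl bromoacetate, BrCC(=O)OCC
Why: Kinetic deprotonation at C5 and SN2 alkylation of the cross-conjugated lithium dienolate (enolate alkylation) should place the acetate arm anti to the adjacent C6 isopropenyl group, and this trans isomer is also the one favoured if C5 is equilibrated with base.

Step 2
Reactants: 3 acetate-substituted carvone; 4 methylmagnesium bromide
Product: 5 trimethylsilyl enol ether (C9=C10) carrying the new C17 methyl on C8
Conditions: MeMgBr, CuBr·SMe2 (10 mol %), Me3SiCl, HMPA, THF, −78 °C; Et3N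
Reagents that add atoms: methylmagnesium bromide, C[Mg]Br; chlorotrimethylsilane, C[Si](C)(C)Cl
Why: Copper-catalysed conjugate addition with in situ O-silylation should deliver methyl axially to C8 anti to the C6 isopropenyl group (the usual course for carvone), which puts C17 cis to the C5 arm and fixes the enolate regiospecifically as the C9=C10 silyl enol ether.

Step 3
Reactants: 5 silyl enol ether; 6 but-3-en-2-one
Product: 7 ring B diketo ester with quaternary C9
Conditions: BF3·OEt2, i-PrOH, CH2Cl2, −78 °C
Reagents that add atoms: but-3-en-2-one, CC(=O)C=C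
Why: In this Mukaiyama–Michael addition the enone should approach C9 from the lower face, opposite the adjacent pseudo-axial C17 methyl and the C5 arm, so that C20 ends cis to C17 and the 3-oxobutyl chain trans.

Step 4
Reactants: 7 diketo ester
Product: 8 C13 ethylene ketal
Conditions: Me3SiOCH2CH2OSiMe3, Me3SiOTf (cat.), CH2Cl2, −78 → −20 °C
Reagents that add atoms: 1,2-bis(trimethylsilyloxy)ethane, C[Si](C)(C)OCCO[Si](C)(C)C
Why: Silyl-transfer ketalisation at low temperature should select the unhindered methyl ketone over the C10 ketone, which is flanked by quaternary C9 and tertiary C5, and it leaves the ester and the isopropenyl group untouched.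

Step 5
Reactants: 8 keto ester ketal
Product: 10 cis-fused γ-lactone (O–C10 and C5) still bearing the C6 isopropenyl group, via hydroxy ester 9 (not isolated)
Conditions: LiBH(s-Bu)3, THF, −78 °C → rt
Reagents that add atoms: none
Why: In this bulky trialkylborohydride reduction the axial (upper) trajectory at C10 is closed by the syn-axial C17 methyl, so hydride should arrive equatorially from the lower face and give the axial alkoxide cis to the C5 arm, which lactonises on warming by intramolecular transesterification.

Step 6
Reactants: 10 isopropenyl lactone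
Product: 12 cis-fused γ-lactone with C6 as CH2, via methoxy hydroperoxide 11 (not isolated)
Conditions: O3, MeOH, −78 °C; then FeSO4·7H2O, PhSH, −78 °C → rt
Reagents that add atoms: ozone, [O-][O+]=O (atoms appear in 11 only); methanol, CO (atoms appear in 11 only)
Why: Dealkenylative hydrogenation (ozonolysis in methanol, reduction of the hydroperoxide by divalent iron, β-scission of the alkoxy radical, hydrogen-atom transfer from the thiol) should remove the control element as methyl acetate and leave a methylene at C6 without touching any other stereocentre.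

Step 7
Reactants: 12 lactone; 13 allyl bromide
Product: 14 C4-allyl lactone
Conditions: LiN(i-Pr)2, THF, −78 °C; then allyl bromide, −78 → −40 °C
Reagents that add atoms: allyl bromide, BrCC=C
Why: Lactone enolate alkylation installs the future C3–C1 unit, entering on the convex face (cis to H5); this C4 configuration is transient because C4 is enolised again in step 8.

Step 8
Reactants: 14 allyl lactone; 15 iodomethane
Product: 16 C4-methyl C4-allyl lactone
Conditions: LiN(i-Pr)2, THF/HMPA, −78 °C; then MeI, −78 → 0 °C
Reagents that add atoms: iodomethane, CI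
Why: The second enolate alkylation creates quaternary C4; in the cis-fused bicycle the electrophile should again approach the convex face, syn to H5 and anti to the C5–C6 bond, so methyl ends cis to H5 and the allyl group on the ring B side, which is the C4 configuration of the target.

Step 9
Reactants: 16 dialkylated lactone
Product: 17 diol (axial C10–OH, primary C18–OH)
Conditions: LiAlH4, THF, 0 °C → reflux
Reagents that add atoms: none
Why: Hydride reduction of the lactone to the 1,4-diol touches no stereocentre and leaves the ketal and the terminal alkene intact.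

Step 10
Reactants: 17 diol
Product: 18 C18 tert-butyldiphenylsilyl ether
Conditions: t-BuPh2SiCl, imidazole, DMF, rt
Reagents that add atoms: tert-butyl(chloro)diphenylsilane, CC(C)(C)[Si](Cl)(c1ccccc1)c1ccccc1
Why: Silylation should select the primary alcohol over the axial C10 alcohol flanked by C9 and C5; carrying C18 as a silyl ether means no ester competes for low-valent titanium later and no hindered ester has to be cleaved beside the allylic propanoate.

Step 11
Reactants: 18 silyl ether
Product: 20 C1,C10-diol, via B-alkyl-9-BBN adduct 19 (not isolated)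
Conditions: 9-BBN, THF, 0 °C → rt; then NaOH, H2O2, 0 °C
Reagents that add atoms: 9-borabicyclo[3.3.1]nonane, B1C2CCCC1CCC2 (boron and ring carbons appear in 19 only); hydrogen peroxide, OO
Why: Anti-Markovnikov hydroboration–oxidation of the terminal alkene places the hydroxyl on C1 with the regioselectivity typical of 9-BBN.

Step 12
Reactants: 20 diol
Product: 21 keto aldehyde (C10 ketone, C1 aldehyde, C13 ketal, C18 silyl ether)
Conditions: Dess–Martin periodinane, NaHCO3, CH2Cl2, rt
Reagents that add atoms: none
Why: Dess–Martin oxidation converts both alcohols in one operation under buffered, non-basic conditions that should leave the enolisable C5 centre unchanged; the temporary C10 stereocentre is removed here.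

Step 13
Reactants: 21 keto aldehyde
Product: 23 halim-1(10)-ene with C13 ketal and C18 silyl ether, via titanium pinacolate 22 (not isolated)
Conditions: TiCl3(DME)1.5, Zn–Cu, DME, reflux; 21 added by syringe pump over 30 h, then reflux 10 h
Reagents that add atoms: titanium trichloride, Cl[Ti](Cl)Cl (titanium appears in 22 only)
Why: Low-valent titanium made from TiCl3 and Zn–Cu transfers single electrons to the C1 aldehyde and the C10 ketone, the ketyl carbons join to the titanium-bound pinacolate 22, and at reflux titanium removes both oxygens to leave the C1=C10 alkene. The closest known reaction type is the intramolecular McMurry coupling of keto aldehydes to cycloalkenes. Ring A closes as a six-membered carbocycle by carbonyl-to-carbonyl C–C bond formation (formally a 6-exo attack of the C1 ketyl on the C10 carbonyl), helped by the fully substituted C4 in the tether. No stereocentre is created, since C1 and C10 both become sp2 and the configuration of the pinacolate is irrelevant. The alkene position is fixed by the carbonyl positions, so it can lie neither toward quaternary C9 nor at C5(10); the ketal and silyl ether are inert, and slow addition at high dilution favours ring closure over intermolecular aldehyde coupling. The C5 configuration should survive because the medium is non-basic and the six-ring closure is fast.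

Step 14
Reactants: 23 ketal
Product: 24 C13 methyl ketone
Conditions: PPTS, acetone/H2O, 50 °C
Reagents that add atoms: water, O
Why: Mild acid-catalysed ketal hydrolysis should free the ketone without moving the trisubstituted C1=C10 alkene or cleaving the hindered silyl ether.

Step 15
Reactants: 24 methyl ketone; 25 triethyl phosphonoacetate
Product: 26 ethyl (E)-enoate (C13=C14)
Conditions: NaH, (EtO)2P(O)CH2CO2Et, THF, 0 °C → reflux
Reagents that add atoms: triethyl phosphonoacetate, CCOC(=O)CP(=O)(OCC)OCC
Why: Horner–Wadsworth–Emmons olefination should favour the E isomer, in which the ester lies opposite the larger C12 chain, and any Z isomer can be removed by chromatography here or at the next stage.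

Step 16
Reactants: 26 enoate
Product: 27 (E)-allylic alcohol (C15–OH)
Conditions: i-Bu2AlH, CH2Cl2, −78 °C
Reagents that add atoms: none
Why: 1,2-Reduction of the α,β-unsaturated ester by the aluminium hydride gives the allylic alcohol with the alkene geometry retained.

Step 17
Reactants: 27 allylic alcohol; 28 propanoic anhydride
Product: 29 C15 propanoate
Conditions: (EtCO)2O, pyridine, DMAP (cat.), CH2Cl2, 0 °C → rt
Reagents that add atoms: propanoic anhydride, CCC(=O)OC(=O)CC
Why: DMAP-catalysed acylation of the only free hydroxyl.

Step 18
Reactants: 29 silyl ether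
Product: 30 C18 primary alcohol
Conditions: HF·pyridine, pyridine, THF, 0 °C → rt
Reagents that add atoms: none
Why: Fluoride-driven desilylation in a pyridine-buffered medium should spare the allylic ester and both alkenes.

Step 19
Reactants: 30 primary alcohol
Product: 32 target acid CNP0223570.1, via aldehyde 31 (not isolated)
Conditions: TEMPO (cat.), PhI(OAc)2, CH2Cl2, rt; then t-BuOH/H2O, 2-methylbut-2-ene, NaH2PO4, NaClO2, rt
Reagents that add atoms: sodium chlorite, [Na+].[O-]Cl=O
Why: Oxoammonium oxidation to the aldehyde followed in the same flask by Pinnick oxidation gives the acid; the aldehyde carbon sits on quaternary C4 and cannot epimerise, and the alkene scavenger protects both trisubstituted double bonds from hypochlorous acid.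

**Compound list**

1 | (R)-(−)-carvone, (5R)-2-methyl-5-(prop-1-en-2-yl)cyclohex-2-en-1-one | CC1=CC[C@H](CC1=O)C(C)=C | starting material
2 | ethyl bromoacetate | BrCC(=O)OCC | starting material
3 | ethyl 2-[(1S,6R)-3-methyl-2-oxo-6-(prop-1-en-2-yl)cyclohex-3-en-1-yl]acetate (C5 arm trans to C6 isopropenyl) | CC1=CC[C@@H](C(C)=C)[C@H](CC(=O)OCC)C1=O | intermediate
4 | methylmagnesium bromide | C[Mg]Br | starting material
5 | ethyl 2-[3,4-dimethyl-6-(prop-1-en-2-yl)-2-(trimethylsilyloxy)cyclohex-2-en-1-yl]acetate; C17 methyl cis to the C5 arm, trans to the isopropenyl | CC1=C(O[Si](C)(C)C)[C@@H](CC(=O)OCC)[C@H](C(C)=C)C[C@H]1C | intermediate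
6 | but-3-en-2-one | CC(=O)C=C | starting material
7 | ethyl 2-[3,4-dimethyl-2-oxo-3-(3-oxobutyl)-6-(prop-1-en-2-yl)cyclohexyl]acetate; C17, C20 and the C5 arm on the upper face, oxobutyl chain and isopropenyl on the lower face | CC(=O)CC[C@]1(C)C(=O)[C@@H](CC(=O)OCC)[C@H](C(C)=C)C[C@H]1C | intermediate
8 | C13 ethylene ketal of 7 (2-methyl-1,3-dioxolan-2-yl at C13) | CC1(OCCO1)CC[C@]2(C)C(=O)[C@@H](CC(=O)OCC)[C@H](C(C)=C)C[C@H]2C | intermediate
9 | C10 axial alcohol of 8 (hydroxyl on the upper face, cis to the C5 arm), formed as its lithium alkoxide | CC1(OCCO1)CC[C@]2(C)[C@@H](O)[C@@H](CC(=O)OCC)[C@H](C(C)=C)C[C@H]2C | intermediate (not isolated)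
10 | cis-fused γ-lactone O–C10/C18(=O)–C4H2–C5 with the C6 isopropenyl and the C13 ketal | CC1(OCCO1)CC[C@]2(C)[C@H]3OC(=O)C[C@H]3[C@H](C(C)=C)C[C@H]2C | intermediate
11 | lactone 10 with the isopropenyl replaced by a 2-hydroperoxy-2-methoxypropan-2-yl group (configuration at that carbon undefined) | CC1(OCCO1)CC[C@]2(C)[C@H]3OC(=O)C[C@H]3[C@H](C(C)(OC)OO)C[C@H]2C | intermediate (not isolated)
12 | cis-fused γ-lactone with C6 as CH2 | CC1(OCCO1)CC[C@]2(C)[C@H]3OC(=O)C[C@H]3CC[C@H]2C | intermediate
13 | allyl bromide | BrCC=C | starting material
14 | C4-allyl lactone, allyl cis to H5 | CC1(OCCO1)CC[C@]2(C)[C@H]3OC(=O)[C@H](CC=C)[C@H]3CC[C@H]2C | intermediate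
15 | iodomethane | CI | starting material
16 | C4-methyl C4-allyl lactone, methyl cis to H5, allyl on the ring B side | CC1(OCCO1)CC[C@]2(C)[C@H]3OC(=O)[C@@](C)(CC=C)[C@H]3CC[C@H]2C | intermediate
17 | diol: axial C10–OH (upper face), C18H2OH, allyl and methyl on C4, C13 ketal | CC1(OCCO1)CC[C@]2(C)[C@@H](O)[C@H](CC[C@H]2C)[C@@](C)(CO)CC=C | intermediate
18 | C18 tert-butyldiphenylsilyl ether of 17 | CC1(OCCO1)CC[C@]2(C)[C@@H](O)[C@H](CC[C@H]2C)[C@@](C)(CO[Si](c3ccccc3)(c4ccccc4)C(C)(C)C)CC=C | intermediate
19 | C1 B-alkyl-9-borabicyclo[3.3.1]nonane derived from 18 | CC1(OCCO1)CC[C@]2(C)[C@@H](O)[C@H](CC[C@H]2C)[C@@](C)(CO[Si](c3ccccc3)(c4ccccc4)C(C)(C)C)CCCB5C6CCCC5CCC6 | intermediate (not isolated)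
20 | C1,C10-diol with C18 silyl ether and C13 ketal | CC1(OCCO1)CC[C@]2(C)[C@@H](O)[C@H](CC[C@H]2C)[C@@](C)(CO[Si](c3ccccc3)(c4ccccc4)C(C)(C)C)CCCO | intermediate
21 | ring B keto aldehyde: C10 ketone, C1 aldehyde on the C4 arm, C18 silyl ether, C13 ketal | CC1(OCCO1)CC[C@]2(C)C(=O)[C@H](CC[C@H]2C)[C@@](C)(CO[Si](c3ccccc3)(c4ccccc4)C(C)(C)C)CCC=O | intermediate
22 | titanium-bound C1–C10 pinacolate, drawn as a cyclic titanium diolate with the other ligands on titanium omitted; configuration at C1 and C10 undefined | CC1(OCCO1)CC[C@]2(C)C34O[Ti]OC3CC[C@](C)(CO[Si](c5ccccc5)(c6ccccc6)C(C)(C)C)[C@H]4CC[C@H]2C | intermediate (not isolated)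
23 | halim-1(10)-ene with C18 silyl ether and C13 ketal | CC1(OCCO1)CC[C@]2(C)C3=CCC[C@](C)(CO[Si](c4ccccc4)(c5ccccc5)C(C)(C)C)[C@H]3CC[C@H]2C | intermediate
24 | C13 methyl ketone | CC(=O)CC[C@]1(C)C2=CCC[C@](C)(CO[Si](c3ccccc3)(c4ccccc4)C(C)(C)C)[C@H]2CC[C@H]1C | intermediate
25 | triethyl phosphonoacetate | CCOC(=O)CP(=O)(OCC)OCC | starting material
26 | ethyl (13E)-enoate | CCOC(=O)/C=C(\C)CC[C@]1(C)C2=CCC[C@](C)(CO[Si](c3ccccc3)(c4ccccc4)C(C)(C)C)[C@H]2CC[C@H]1C | intermediate
27 | (13E)-allylic alcohol, C15–OH | OC/C=C(\C)CC[C@]1(C)C2=CCC[C@](C)(CO[Si](c3ccccc3)(c4ccccc4)C(C)(C)C)[C@H]2CC[C@H]1C | intermediate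
28 | propanoic anhydride | CCC(=O)OC(=O)CC | starting material
29 | C15 propanoate with C18 silyl ether | CCC(=O)OC/C=C(\C)CC[C@]1(C)C2=CCC[C@](C)(CO[Si](c3ccccc3)(c4ccccc4)C(C)(C)C)[C@H]2CC[C@H]1C | intermediate
30 | C15 propanoate with C18 primary alcohol | CCC(=O)OC/C=C(\C)CC[C@]1(C)C2=CCC[C@](C)(CO)[C@H]2CC[C@H]1C | intermediate
31 | C15 propanoate with C18 aldehyde | CCC(=O)OC/C=C(\C)CC[C@]1(C)C2=CCC[C@](C)(C=O)[C@H]2CC[C@H]1C | intermediate (not isolated)
32 | (4S,5S,8R,9S,13E)-15-propanoyloxyhalima-1(10),13-dien-18-oic acid, CNP0223570.1 | CCC(=O)OC/C=C(\C)CC[C@]1(C)C2=CCC[C@](C)(C(=O)O)[C@H]2CC[C@H]1C | target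

**Summary**

Total step count: 19. Longest linear sequence: 19 steps, from 1 to 32.

Steps most likely to fail:

Step 13. The coupling may stall at the pinacolate stage, and the long reflux needed for deoxygenation may allow titanium-mediated enolisation toward C5 and loss of that configuration. The fallback keeps the same C1–C10 reductive carbonyl coupling but separates bond formation from deoxygenation. It sets out from 21: samarium diiodide (SmI2, t-BuOH, THF, −78 °C) should effect ketyl–carbonyl pinacol cyclisation to the cis-1,10-diol F1. 1,1'-Thiocarbonyldiimidazole with DMAP in hot toluene converts it into the cyclic thiocarbonate F2. Corey–Winter olefination with 1,3-dimethyl-2-phenyl-1,3,2-diazaphospholidine at 40 °C then gives the alkene by syn elimination, and the route is rejoined at 23.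

Step 3. Protodesilylation of the congested silyl enol ether may outrun C–C bond formation at the fully substituted C9. The fallback sets out from 5 and uses but-3-yn-2-one, a linear and stronger acceptor, under the same Lewis acid conditions to give the (E)-enedione F3. Chemoselective conjugate reduction with [(Ph3P)CuH]6 in wet benzene should leave the isopropenyl group, the ester and the hindered ring ketone alone. It returns to the route at 7.

Step 15. Olefination of a methyl ketone may give poor E/Z discrimination, with isomers that are hard to separate. The fallback sets out from 24: LiN(i-Pr)2 and ClP(O)(OEt)2 give the terminal enol diethyl phosphate F4, and excess LiN(i-Pr)2 eliminates it to the terminal alkyne F5. Zirconium-catalysed methylalumination (Me3Al, Cp2ZrCl2, CH2Cl2), followed by n-BuLi and paraformaldehyde, adds methyl and the hydroxymethyl carbon syn across the alkyne. This should give only the E allylic alcohol and rejoins the route at 27, bypassing 26.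

**Further compounds**

F1 | step 13 | cis-1,10-diol of the closed ring A (hydroxyls cis; configuration relative to C5 not fixed), C18 silyl ether, C13 ketal | CC1(OCCO1)CC[C@]2(C)C3(O)C(O)CC[C@](C)(CO[Si](c4ccccc4)(c5ccccc5)C(C)(C)C)[C@H]3CC[C@H]2C
F2 | step 13 | cyclic 1,10-thiocarbonate of F1 | CC1(OCCO1)CC[C@]2(C)C34OC(=S)OC3CC[C@](C)(CO[Si](c5ccccc5)(c6ccccc6)C(C)(C)C)[C@H]4CC[C@H]2C
F3 | step 3 | (E)-enedione: 7 with a C11=C12 double bond | CC(=O)/C=C/[C@]1(C)C(=O)[C@@H](CC(=O)OCC)[C@H](C(C)=C)C[C@H]1C
F4 | step 15 | terminal enol diethyl phosphate of ketone 24 | C=C(OP(=O)(OCC)OCC)CC[C@]1(C)C2=CCC[C@](C)(CO[Si](c3ccccc3)(c4ccccc4)C(C)(C)C)[C@H]2CC[C@H]1C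
F5 | step 15 | terminal alkyne (C13≡CH) | C#CCC[C@]1(C)C2=CCC[C@](C)(CO[Si](c3ccccc3)(c4ccccc4)C(C)(C)C)[C@H]2CC[C@H]1C
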